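| flask | electrophile | free base | protonated nucleophile | scavenger | protic impurity | remark | time |
|---|---|---|---|---|---|---|---|
| dusk | 0.40 M | 0.75 M | 0.44 M | 0.20 M | 0.20 M | run made earlier |  |
| autumn | 0.40 M | 1.1 M | 0.44 M | 0.20 M | 0.20 M | run made earlier |  |
| west | 0.40 M | 1.60 M | 0.440 M | 0.200 M | 0.200 M |  | 20 h |
| north-west | 0.40 M | 1.20 M | 0.440 M | 0.200 M | 0.200 M |  | 20 h |

| run | time / h | electrophile / % | target / % |
|---|---|---|---|
| dusk | 1.50 | 88.5 | 3.0 |
| dusk | 4.00 | 70.9 | 7.8 |
| dusk | 8.00 | 52.9 | 11.9 |
| dusk | 20.0 | 30.5 | 21.5 |
| autumn | 5.00 | 63.9 | 7.9 |
| autumn | 10.0 | 47.4 | 16.9 |
| autumn | 15.0 | 35.6 | 20.9 |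
| autumn | 20.0 | 29.2 | 27.3 |

(each reading ± 1 percentage point)

- part of the electrophile that has reacted at the end, west
- part of the electrophile that has reacted at the end, north-west
- what raising the concentration of free base from its lowest to its highest value here does to the part of the electrophile that has reacted (changes below 5 percentage points count as none) (it falls / it rises / no change)

- what is said of acid set free includes idle adduct
- on the list of suspects stand: target -> over-reaction product; nucleophile + acid set free <-> protonated nucleophile; acid set free + free base <-> salt of the base; electrophile + nucleophile -> acid set free + target; nucleophile + acid set free <-> idle adduct; electrophile + protic impurity -> quenched substrate; acid set free + scavenger -> scavenged by-product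

1. Late in the autumn run, at 20.0 h, 70.8% of the electrophile has gone, but 27.3% has become target. So I follow one electrophile molecule and ask for its chances at the fork between nucleophile and protic impurity.

2. First I take the main step by itself, as pseudo-first-order in electrophile. Autumn target at the end, divided by the area under the autumn electrophile curve, gives a constant k = 0.0258 h⁻¹. By itself, that constant gives 40.3% conversion at that time.

3. Now I add the quench, which consumes protic impurity one for one. At each moment the molecule reaches target with chance κ/(κ + [protic impurity]). Holding κ constant, I integrate to [target] = κ ln(charged [protic impurity]/[protic impurity]). In the autumn run at 10.0 h, I take loss minus target as the quenched substrate, hence the impurity left, and so read κ = 0.0540 M, a reading that carries the scatter of those readings. This is the even-odds concentration, the [protic impurity] at which both routes are equally likely. At the autumn charge the target chance is 21.3%, since the impurity stands above κ.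

4. I let the acid and base steps act through κ, by way of [nucleophile]. From dusk to autumn, free base rises, yet the electrophile left at the end differs by 1.3 percentage points, below the margin. I therefore carry κ and the autumn impurity left at the end, 0.0260 M, to west and north-west. Impurity consumed plus κ ln(charged/left), over charged [electrophile], gives my estimate of 71.0% for both flasks. The same figure for both is my assumption, taken from the dusk-to-autumn difference, and on that ground I expect no change.

5. The forecast gives 75% for west, 72% for north-west and no change: “The gain of about 3 points is below the 5-point threshold.” My figure lies below both of its numbers.

The flasks give 72.9% for west and 70.9% for north-west, and no change, the change being 2.1 points.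

    target → over-reaction product (k = 1.40 × 10⁻⁴ h⁻¹)
    nucleophile + acid set free ⇌ protonated nucleophile, settled at all times (K = 1100 M⁻¹)
    acid set free + free base ⇌ salt of the base (K = 190 M⁻¹, k = 1.40 M⁻¹ h⁻¹)
    electrophile + nucleophile → acid set free + target (k = 0.660 M⁻¹ h⁻¹)
    nucleophile + acid set free ⇌ idle adduct, settled at all times (K = 150 M⁻¹)
    electrophile + protic impurity → quenched substrate (k = 0.500 M⁻¹ h⁻¹)
    acid set free + scavenger → scavenged by-product (k = 3.00 M⁻¹ h⁻¹)

In west, 13% of the charged protic impurity is left at 20.0 h, and κ then puts conversion at 70.8%. With all other amounts and the time held, the west answer moves by 5 points when its protic impurity reaches 0.166 M or 0.238 M, and I would test the forecast for west by a run at either amount. The neighbour flask is west with 0.080 M of protic impurity, and the same κ puts its target chance at charge at 40.3%. With 6.9% of that impurity left, κ gives 54.7% conversion, and the neighbour flask gives 53.6%.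

All runs stem from a simulated flask for substances that don't exist; scatter was added.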